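**Plan**

- Labdane numbering is used: ring A = C1–C5 and C10, ring B = C5–C10, C20 = the CH2OAc carbon on C10. The bonds are cut in this order: the C2–O angelate and C20–O acetate, then C9–C11 (side chain C11–C16, taken from (R)-linalool), then C8–C17, then C2=C3 of ring A, and last C4–C5 and C1–C10.
- The feature that makes the key step possible lies in ring B. The quaternary C10 (bearing C20 at carboxyl level) and the tertiary C5 (bonded to the quaternary C4) lie next to C9. With C9 as a ketone, C10 and C5 are the α and β carbons of an enone ester, C4 is the α carbon of an isobutyric thioester, and C1 is the end of an allyl unit.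
- In the forward direction ring B is bought and one flask forms C4–C5 and C1–C10. Ring A then closes by metathesis. The C9 ketone brings in C17 and the side chain, a 1,3-carbonyl transposition and a reductive allylic shift place C7=C8 and 9-H, and the esters come last.
- Stereochemistry: C5 comes from a chiral copper catalyst and C10 from C5 (allyl enters trans). C2 and C3 come from α-face osmylation. C9 comes from suprafacial hydrogen delivery by a 7α-diazene, which is made from the 7β-alcohol by Mitsunobu inversion. C13 comes from the chiral pool.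

Key step: step 3

Assumption: the sense of induction of the copper catalyst on this cyclic acceptor cannot be read safely from acyclic models; of the two equally available enantiomers of the ligand, the one that favours the required C5 face is fixed in a first screen and the route is written for it.

**Route**

Step 1
Reactants: 1 methyl 2-oxocyclohexane-1-carboxylate
Product: 3 methyl 6-oxocyclohex-1-ene-1-carboxylate, via methyl 2-oxo-1-(phenylselanyl)cyclohexane-1-carboxylate 2 (not isolated)
Conditions: PhSeCl, pyridine, CH2Cl2, 0 °C; then 30% aq H2O2, 0 °C → rt; used at once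
Reagents that add atoms: none
Why: α-Selenenylation of the enolised β-keto ester at C10 followed by selenoxide syn-elimination, for which only the C5 methylene offers a β-hydrogen, is the standard entry to 2-carboalkoxycycloalkenones.

Step 2
Reactants: 4 S-ethyl 2-methylpropanethioate
Product: 5 {[1-(ethylsulfanyl)-2-methylprop-1-en-1-yl]oxy}trimethylsilane
Conditions: LiN(i-Pr)2, THF, −78 °C; Me3SiCl, −78 °C → rt
Reagents that add atoms: chlorotrimethylsilane, C[Si](C)(C)Cl
Why: Deprotonation of the thioester and O-silylation of its lithium enolate is the usual silyl ketene acetal synthesis, and the two identical methyl groups remove any question of double-bond geometry.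

Step 3
Reactants: 3 methyl 6-oxocyclohex-1-ene-1-carboxylate; 5 {[1-(ethylsulfanyl)-2-methylprop-1-en-1-yl]oxy}trimethylsilane; 6 allyl bromide
Product: 8 methyl (1R,2R)-1-allyl-2-[1-(ethylsulfanyl)-2-methyl-1-oxopropan-2-yl]-6-oxocyclohexane-1-carboxylate, via Michael adduct β-keto ester 7 (not isolated)
Conditions: [Cu(t-Bu-box)](SbF6)2 (10 mol %, enantiomer chosen for the configuration of 8; t-Bu-box = 2,2'-(propane-2,2-diyl)bis(4-tert-butyl-4,5-dihydrooxazole)), (CF3)2CHOH (1.1 equiv), CH2Cl2–PhMe, −78 → −20 °C; volatiles removed in the same flask; DMF, Cs2CO3, 6, 0 °C → rt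
Reagents that add atoms: none
Why: The ketone and ester oxygens of 3 chelate the divalent copper centre, the ketene acetal 5 attacks the activated C5 through an open transition state (Mukaiyama–Michael addition, C4–C5), and (CF3)2CHOH takes over the Me3Si group and protonates the copper enolate so that the catalyst is released and 7 builds up. Cs2CO3 then forms the caesium enolate of 7, which displaces bromide from 6 in an SN2 alkylation (C1–C10). The closest known reactions are the copper bis(oxazoline)-catalysed additions of thioester silyl ketene acetals to alkylidene malonates and 2-carboalkoxycycloalkenones and the trans-selective alkylation of 3-substituted 2-oxocycloalkanecarboxylates. No ring closes in this step. C5 is set by the catalyst, whose tert-butyl groups leave one face of the flat chelated acceptor open, and C10 is set by C5, because the tert-alkyl group turns pseudoaxial to escape allylic strain with the enolate ester and so sends the allyl group to the opposite face, leaving C20 cis to C4. The step needs 1,4- over 1,2-addition, secured by two-point binding and the soft nucleophile, and C- over O-allylation, secured by the soft bromide (any allyl enol ether should be funnelled to 8 by Claisen rearrangement on warming), while the thioester, lacking α-hydrogens, stays a spectator.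

Step 4
Reactants: 8 methyl (1R,2R)-1-allyl-2-[1-(ethylsulfanyl)-2-methyl-1-oxopropan-2-yl]-6-oxocyclohexane-1-carboxylate
Product: 9 methyl (1R,2S)-1-allyl-2-(2-methyl-1-oxopropan-2-yl)-6-oxocyclohexane-1-carboxylate
Conditions: Et3SiH, Pd/CaCO3 poisoned with Pb(OAc)2 (5 mol % Pd), 1-decene, acetone, rt
Reagents that add atoms: none
Why: In the Fukuyama reduction zerovalent palladium inserts into the C–S bond and the acylpalladium species is reduced by the silane, which leaves ketone and ester alone, while the poisoned catalyst and the sacrificial alkene keep the allyl group from being hydrogenated.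

Step 5
Reactants: 9 methyl (1R,2S)-1-allyl-2-(2-methyl-1-oxopropan-2-yl)-6-oxocyclohexane-1-carboxylate
Product: 10 methyl (1R,2S)-1-allyl-2-(2-methylbut-3-en-2-yl)-6-oxocyclohexane-1-carboxylate
Conditions: Ph3PCH3Br, KN(SiMe3)2, THF, 0 °C; ylide (1.05 equiv) added to 9, −78 → 0 °C
Reagents that add atoms: methyltriphenylphosphonium bromide, C[P+](c1ccccc1)(c1ccccc1)c1ccccc1.[Br-]
Why: Wittig methylenation is far faster at the aldehyde than at the ketone flanked by the quaternary C10, so one equivalent of ylide at low temperature should convert only C3.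

Step 6
Reactants: 10 methyl (1R,2S)-1-allyl-2-(2-methylbut-3-en-2-yl)-6-oxocyclohexane-1-carboxylate
Product: 11 methyl (4aS,8aR)-5,5-dimethyl-1-oxo-1,3,4,4a,5,8-hexahydronaphthalene-8a(2H)-carboxylate (trans-fused rings A and B, C2=C3, C9 ketone, 10β-CO2Me, 5α-H)
Conditions: second-generation Grubbs catalyst (H2IMes)(PCy3)Cl2Ru=CHPh (5 mol %), CH2Cl2, reflux
Reagents that add atoms: none
Why: Ring-closing metathesis starts at the unhindered allyl group and closes the six-membered ring A (C2=C3) onto the neopentylic vinyl group, and since the two chains are trans-diequatorial on ring B the trans-decalin results without a new stereocentre.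

Step 7
Reactants: 11 trans-fused C2=C3 keto ester
Product: 12 methyl 2α,3α-dihydroxy-4,4-dimethyl-9-oxo-trans-decalin-10β-carboxylate (labdane numbering, 5α-H)
Conditions: OsO4 (5 mol %), N-methylmorpholine N-oxide, acetone–H2O, rt
Reagents that add atoms: osmium tetroxide (catalytic oxygen carrier), O=[Os](=O)(=O)=O; N-methylmorpholine N-oxide, C[N+]1([O-])CCOCC1; water, O
Why: Upjohn dihydroxylation is a syn addition, and because the β face of C2=C3 is closed by the axial C10 ester and the axial C4 methyl group the osmate should form on the α face and give the 2α,3α-diol.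

Step 8
Reactants: 12 2α,3α-diol keto ester
Product: 13 2α,3α-O-isopropylidene derivative (acetonide) of 12
Conditions: Me2C(OMe)2, pyridinium p-toluenesulfonate (cat.), CH2Cl2, rt
Reagents that add atoms: 2,2-dimethoxypropane, COC(C)(C)OC
Why: Acid-catalysed transketalisation protects the cis-diol as its five-membered acetonide, which withstands the bases, organometallics, oxidants and hydrides used up to step 20.

Step 9
Reactants: 13 acetonide keto ester
Product: 14 8α-methyl ketone (13 with an equatorial methyl group, C17, at C8)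
Conditions: LiN(i-Pr)2, THF, −78 °C; MeI, −78 → 0 °C
Reagents that add atoms: iodomethane, CI
Why: Alkylation of the only enolate the ketone can form (C10 is quaternary) brings in C17, the methyl group being expected equatorial (8α) because the axial β approach meets the syn-axial ester, although this centre is erased in step 10.

Step 10
Reactants: 14 8α-methyl ketone
Product: 16 8-methyl-7-en-9-one (acetonide and 10β-CO2Me retained), via trimethylsilyl enol ether 15 (not isolated)
Conditions: LiN(i-Pr)2, THF, −78 → 0 °C; Me3SiCl; then Pd(OAc)2 (1.05 equiv), MeCN, rt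
Reagents that add atoms: none
Why: In the Saegusa–Ito oxidation the enol ether, again the only one possible, is palladated at C8 and β-hydride elimination towards C7 gives the conjugated endocyclic enone, any exocyclic isomer being drawn into it by palladium hydride re-addition.

Step 11
Reactants: 17 (R)-(−)-linalool
Product: 18 (R)-linalool tert-butyldimethylsilyl ether
Conditions: t-BuMe2SiOTf, 2,6-lutidine, CH2Cl2, 0 °C
Reagents that add atoms: tert-butyldimethylsilyl triflate, CC(C)(C)[Si](C)(C)OS(=O)(=O)C(F)(F)F
Why: A silyl triflate with a hindered pyridine base is the standard way to silylate a tertiary alcohol, and the future C13 is untouched because only the O–H bond reacts.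

Step 12
Reactants: 18 (R)-linalool tert-butyldimethylsilyl ether
Product: 19 (R)-4-(tert-butyldimethylsilyloxy)-4-methylhex-5-enal
Conditions: O3 (1 equiv, Sudan red 7B end point), CH2Cl2, −78 °C; then Me2S
Reagents that add atoms: ozone, [O-][O+]=O
Why: Ozonolysis follows alkene nucleophilicity, so the trisubstituted isopropylidene double bond is cleaved well before the vinyl group, which is monosubstituted and shielded by the quaternary silyloxy carbon.

Step 13
Reactants: 19 (R)-4-(tert-butyldimethylsilyloxy)-4-methylhex-5-enal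
Product: 20 (R)-4-(tert-butyldimethylsilyloxy)-4-methylhex-5-enoic acid
Conditions: NaClO2, NaH2PO4, 2-methylbut-2-ene, t-BuOH–H2O, rt
Reagents that add atoms: sodium chlorite, [Na+].[O-]Cl=O
Why: Pinnick oxidation converts the aldehyde into the acid under buffered conditions, with 2-methylbut-2-ene taking up the hypochlorous acid that would otherwise attack the vinyl group.

Step 14
Reactants: 20 (R)-4-(tert-butyldimethylsilyloxy)-4-methylhex-5-enoic acid
Product: 22 (R)-tert-butyl[(5-iodo-3-methylpent-1-en-3-yl)oxy]dimethylsilane, via N-acyloxypyridine-2-thione ester 21 (not isolated)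
Conditions: 1-hydroxypyridine-2(1H)-thione, DCC, CH2Cl2, 0 °C → rt, dark; then CHI3, PhH, tungsten lamp, rt
Reagents that add atoms: iodoform, IC(I)I
Why: In the Barton decarboxylative iodination photolysis of the thiohydroxamate ester gives the primary C11 radical, which closes too slowly to a four-membered ring on the vinyl group to compete, abstracts iodine from CHI3 and so loses exactly the one surplus carbon of linalool.

Step 15
Reactants: 22 (R)-tert-butyl[(5-iodo-3-methylpent-1-en-3-yl)oxy]dimethylsilane; 16 8-methyl-7-en-9-one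
Product: 25 tertiary allylic alcohol, the 9β-hydroxy-9α-[(3R)-3-(tert-butyldimethylsilyloxy)-3-methylpent-4-en-1-yl] adduct of 16, via side-chain alkyllithium 23 (not isolated), via side-chain organocerium dichloride 24 (not isolated)
Conditions: 22, t-BuLi (2.1 equiv), Et2O–pentane, −78 °C; anhydrous CeCl3, THF, −78 °C; then 16, −78 → −40 °C; aqueous work-up
Reagents that add atoms: none
Why: Lithium–iodine exchange and transmetallation give a weakly basic, oxophilic organocerium reagent that adds 1,2 to hindered enolisable enones of the 2,6,6-trisubstituted cyclohexenone type in preference to the neopentylic ester, attack from the α face opposite the axial ester being expected, though this C9 centre is erased in step 16.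

Step 16
Reactants: 25 tertiary allylic alcohol
Product: 26 methyl (13R)-13-(tert-butyldimethylsilyloxy)-2α,3α-isopropylidenedioxy-7-oxolabda-8,14-dien-20-oate
Conditions: pyridinium chlorochromate (2–3 equiv), 4 Å molecular sieves, CH2Cl2, rt
Reagents that add atoms: pyridinium chlorochromate, [O-][Cr](=O)(=O)Cl.c1cc[nH+]cc1
Why: In the Babler–Dauben oxidative transposition the chromate ester of the tertiary allylic alcohol shifts [3,3] from C9 to C7 and is then oxidised, which moves the carbonyl group to C7 and leaves the side chain on the C8=C9 double bond.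

Step 17
Reactants: 26 7-oxo-8-ene
Product: 27 methyl (13R)-13-(tert-butyldimethylsilyloxy)-7β-hydroxy-2α,3α-isopropylidenedioxylabda-8,14-dien-20-oate
Conditions: NaBH4, CeCl3·7H2O, MeOH, −78 → 0 °C
Reagents that add atoms: none
Why: Luche reduction gives clean 1,2-reduction, and hydride should enter C7 along the axial α trajectory (the β face lies under the axial C10 ester) to give the pseudoequatorial 7β-alcohol, the ester being inert.

Step 18
Reactants: 27 7β-allylic alcohol
Product: 30 methyl (13R)-13-(tert-butyldimethylsilyloxy)-2α,3α-isopropylidenedioxylabda-7,14-dien-20-oate (9α-H), via 7α-sulfonylhydrazone 28 (not isolated), via 7α-allylic diazene 29 (not isolated)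
Conditions: N-isopropylidene-N'-(2-nitrobenzenesulfonyl)hydrazine, PPh3, diethyl azodicarboxylate, THF, 0 °C → rt; then CF3CH2OH–H2O (1:1), rt
Reagents that add atoms: none
Why: Mitsunobu displacement inverts C7 (β-O to α-N), and after hydrolysis and loss of the sulfinic acid the 7α-diazene hands its hydrogen suprafacially to the α face of C9 in a retro-ene loss of N2 (reductive allylic transposition), which sets 9α-H and moves the olefin to C7=C8.

Step 19
Reactants: 30 7,14-dien-20-oate
Product: 31 (13R)-13-(tert-butyldimethylsilyloxy)-2α,3α-isopropylidenedioxylabda-7,14-dien-20-ol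
Conditions: LiAlH4, THF, 0 °C → reflux; H2O, aq NaOH work-up
Reagents that add atoms: none
Why: Hydride reduction of the only remaining carbonyl group, the hindered axial ester, needs LiAlH4 with warming, which acetonide, silyl ether and isolated alkenes tolerate.

Step 20
Reactants: 31 C20 alcohol
Product: 32 20-acetate of 31
Conditions: Ac2O, pyridine, 4-dimethylaminopyridine (cat.), CH2Cl2, rt
Reagents that add atoms: acetic anhydride, CC(=O)OC(C)=O
Why: Nucleophile-catalysed acetylation meets a single free hydroxyl group, the neopentylic primary C20–OH.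

Step 21
Reactants: 32 20-acetate acetonide
Product: 33 (13R)-20-acetoxy-13-(tert-butyldimethylsilyloxy)labda-7,14-diene-2α,3α-diol
Conditions: AcOH–THF–H2O (3:1:1), 45 °C
Reagents that add atoms: none
Why: Weak aqueous acid hydrolyses the cis-fused acetonide, strained by the neighbouring gem-dimethyl group, while the hindered tertiary silyl ether stays on and keeps the allylic C13 from ionising, and acetate and the C7=C8 olefin are stable.

Step 22
Reactants: 33 2α,3α-diol; 34 angelic acid, (Z)-2-methylbut-2-enoic acid
Product: 36 (13R)-20-acetoxy-2α-angeloyloxy-13-(tert-butyldimethylsilyloxy)labda-7,14-dien-3α-ol, via angelic 2,4,6-trichlorobenzoic anhydride 35 (not isolated)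
Conditions: 34, 2,4,6-Cl3C6H2COCl, Et3N, PhMe, rt; then 33, 80 °C
Reagents that add atoms: none
Why: Mixed-anhydride (Yamaguchi-type) acylation run without 4-dimethylaminopyridine is the established way to transfer the angeloyl group without Z to E isomerisation, and the equatorial 2α-OH should react well ahead of the axial 3α-OH, which is neopentylic to C4.

Step 23
Reactants: 36 13-silyl ether
Product: 37 20-acetoxy-2α-angeloyloxylabda-7,14-diene-3α,13-diol, (2R,3S,5R,9S,10S,13R), CNP0171655.1
Conditions: HF·pyridine, THF–pyridine, 0 °C → rt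
Reagents that add atoms: none
Why: Fluoride-driven Si–O cleavage under weakly acidic, non-basic conditions should free the tertiary alcohol without acyl migration, ester loss, angelate isomerisation or allylic ionisation.

**Compound list**

1 | methyl 2-oxocyclohexane-1-carboxylate | COC(=O)C1CCCCC1=O | starting material
2 | methyl 2-oxo-1-(phenylselanyl)cyclohexane-1-carboxylate (racemic, not isolated) | COC(=O)C1([Se]c2ccccc2)CCCCC1=O | intermediate
3 | methyl 6-oxocyclohex-1-ene-1-carboxylate | COC(=O)C1=CCCCC1=O | intermediate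
4 | S-ethyl 2-methylpropanethioate | CCSC(=O)C(C)C | starting material
5 | {[1-(ethylsulfanyl)-2-methylprop-1-en-1-yl]oxy}trimethylsilane | CCSC(O[Si](C)(C)C)=C(C)C | intermediate
6 | allyl bromide | C=CCBr | starting material
7 | methyl (2R)-2-[1-(ethylsulfanyl)-2-methyl-1-oxopropan-2-yl]-6-oxocyclohexane-1-carboxylate (C10 epimers and enol, not isolated) | O=C1CCC[C@@H](C(C)(C)C(=O)SCC)C1C(=O)OC | intermediate
8 | methyl (1R,2R)-1-allyl-2-[1-(ethylsulfanyl)-2-methyl-1-oxopropan-2-yl]-6-oxocyclohexane-1-carboxylate | O=C1CCC[C@@H](C(C)(C)C(=O)SCC)[C@@]1(CC=C)C(=O)OC | intermediate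
9 | methyl (1R,2S)-1-allyl-2-(2-methyl-1-oxopropan-2-yl)-6-oxocyclohexane-1-carboxylate | O=C1CCC[C@@H](C(C)(C)C=O)[C@@]1(CC=C)C(=O)OC | intermediate
10 | methyl (1R,2S)-1-allyl-2-(2-methylbut-3-en-2-yl)-6-oxocyclohexane-1-carboxylate | O=C1CCC[C@@H](C(C)(C)C=C)[C@@]1(CC=C)C(=O)OC | intermediate
11 | methyl (4aS,8aR)-5,5-dimethyl-1-oxo-1,3,4,4a,5,8-hexahydronaphthalene-8a(2H)-carboxylate | O=C1CCC[C@H]2C(C)(C)C=CC[C@]12C(=O)OC | intermediate
12 | methyl 2α,3α-dihydroxy-4,4-dimethyl-9-oxo-trans-decalin-10β-carboxylate (5α-H) | O=C1CCC[C@H]2C(C)(C)[C@H](O)[C@H](O)C[C@]12C(=O)OC | intermediate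
13 | 2α,3α-acetonide of 12 | O=C1CCC[C@H]2C(C)(C)[C@@H]3OC(C)(C)O[C@@H]3C[C@]12C(=O)OC | intermediate
14 | 8α-methyl derivative of 13 | O=C1[C@H](C)CC[C@H]2C(C)(C)[C@@H]3OC(C)(C)O[C@@H]3C[C@]12C(=O)OC | intermediate
15 | C8=C9 trimethylsilyl enol ether of 14 (not isolated) | C[Si](C)(C)OC1=C(C)CC[C@H]2C(C)(C)[C@@H]3OC(C)(C)O[C@@H]3C[C@]12C(=O)OC | intermediate
16 | 8-methyl-7-en-9-one, acetonide, 10β-CO2Me | O=C1C(C)=CC[C@H]2C(C)(C)[C@@H]3OC(C)(C)O[C@@H]3C[C@]12C(=O)OC | intermediate
17 | (R)-(−)-linalool | C=C[C@](C)(O)CCC=C(C)C | starting material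
18 | (R)-linalool tert-butyldimethylsilyl ether | C=C[C@](C)(O[Si](C)(C)C(C)(C)C)CCC=C(C)C | intermediate
19 | (R)-4-(tert-butyldimethylsilyloxy)-4-methylhex-5-enal | C=C[C@](C)(O[Si](C)(C)C(C)(C)C)CCC=O | intermediate
20 | (R)-4-(tert-butyldimethylsilyloxy)-4-methylhex-5-enoic acid | C=C[C@](C)(O[Si](C)(C)C(C)(C)C)CCC(=O)O | intermediate
21 | 2-thioxopyridin-1(2H)-yl ester of 20 (not isolated) | C=C[C@](C)(O[Si](C)(C)C(C)(C)C)CCC(=O)On1ccccc1=S | intermediate
22 | (R)-tert-butyl[(5-iodo-3-methylpent-1-en-3-yl)oxy]dimethylsilane | C=C[C@](C)(O[Si](C)(C)C(C)(C)C)CCI | intermediate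
23 | alkyllithium from 22 (not isolated) | C=C[C@](C)(O[Si](C)(C)C(C)(C)C)CC[Li] | intermediate
24 | alkylcerium dichloride from 23 (not isolated) | C=C[C@](C)(O[Si](C)(C)C(C)(C)C)CC[Ce](Cl)Cl | intermediate
25 | 9β-hydroxy-9α-alkyl adduct of 16 and 24 | C=C[C@](C)(O[Si](C)(C)C(C)(C)C)CC[C@]1(O)C(C)=CC[C@H]2C(C)(C)[C@@H]3OC(C)(C)O[C@@H]3C[C@]12C(=O)OC | intermediate
26 | methyl (13R)-13-(tert-butyldimethylsilyloxy)-2α,3α-isopropylidenedioxy-7-oxolabda-8,14-dien-20-oate | C=C[C@](C)(O[Si](C)(C)C(C)(C)C)CCC1=C(C)C(=O)C[C@H]2C(C)(C)[C@@H]3OC(C)(C)O[C@@H]3C[C@]12C(=O)OC | intermediate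
27 | 7β-alcohol of 26 | C=C[C@](C)(O[Si](C)(C)C(C)(C)C)CCC1=C(C)[C@@H](O)C[C@H]2C(C)(C)[C@@H]3OC(C)(C)O[C@@H]3C[C@]12C(=O)OC | intermediate
28 | 7α-[N-(2-nitrobenzenesulfonyl)-N'-isopropylidenehydrazinyl] derivative (not isolated) | C=C[C@](C)(O[Si](C)(C)C(C)(C)C)CCC1=C(C)[C@H](N(N=C(C)C)S(=O)(=O)c4ccccc4[N+](=O)[O-])C[C@H]2C(C)(C)[C@@H]3OC(C)(C)O[C@@H]3C[C@]12C(=O)OC | intermediate
29 | 7α-allylic diazene (not isolated) | C=C[C@](C)(O[Si](C)(C)C(C)(C)C)CCC1=C(C)[C@H](N=N)C[C@H]2C(C)(C)[C@@H]3OC(C)(C)O[C@@H]3C[C@]12C(=O)OC | intermediate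
30 | methyl (13R)-13-(tert-butyldimethylsilyloxy)-2α,3α-isopropylidenedioxylabda-7,14-dien-20-oate | C=C[C@](C)(O[Si](C)(C)C(C)(C)C)CC[C@H]1C(C)=CC[C@H]2C(C)(C)[C@@H]3OC(C)(C)O[C@@H]3C[C@]12C(=O)OC | intermediate
31 | (13R)-13-(tert-butyldimethylsilyloxy)-2α,3α-isopropylidenedioxylabda-7,14-dien-20-ol | C=C[C@](C)(O[Si](C)(C)C(C)(C)C)CC[C@H]1C(C)=CC[C@H]2C(C)(C)[C@@H]3OC(C)(C)O[C@@H]3C[C@]12CO | intermediate
32 | 20-acetate of 31 | C=C[C@](C)(O[Si](C)(C)C(C)(C)C)CC[C@H]1C(C)=CC[C@H]2C(C)(C)[C@@H]3OC(C)(C)O[C@@H]3C[C@]12COC(C)=O | intermediate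
33 | (13R)-20-acetoxy-13-(tert-butyldimethylsilyloxy)labda-7,14-diene-2α,3α-diol | C=C[C@](C)(O[Si](C)(C)C(C)(C)C)CC[C@H]1C(C)=CC[C@H]2C(C)(C)[C@H](O)[C@H](O)C[C@]12COC(C)=O | intermediate
34 | angelic acid | C/C=C(/C)C(=O)O | starting material
35 | angelic 2,4,6-trichlorobenzoic anhydride (not isolated) | C/C=C(/C)C(=O)OC(=O)c1c(Cl)cc(Cl)cc1Cl | intermediate
36 | (13R)-20-acetoxy-2α-angeloyloxy-13-(tert-butyldimethylsilyloxy)labda-7,14-dien-3α-ol | C=C[C@](C)(O[Si](C)(C)C(C)(C)C)CC[C@H]1C(C)=CC[C@H]2C(C)(C)[C@H](O)[C@H](OC(=O)/C(C)=C\C)C[C@]12COC(C)=O | intermediate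
37 | 20-acetoxy-2α-angeloyloxylabda-7,14-diene-3α,13-diol, (2R,3S,5R,9S,10S,13R) | C=C[C@](C)(O)CC[C@H]1C(C)=CC[C@H]2C(C)(C)[C@H](O)[C@H](OC(=O)/C(C)=C\C)C[C@]12COC(C)=O | target

**Step count**

Total step count: 23. Longest linear sequence: 18 steps (steps 1, 3–10 and 15–23, from 1 to 37).

**Steps most likely to fail**

Step 3. The fully substituted ketene acetal may add only slowly to the crowded chelate. The reacting carbon C5 also lies far from the tert-butyl groups of the ligand, so discrimination between the two faces may be poor and the enantiomeric purity of everything downstream would suffer.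
- The fallback gives up catalytic induction for a racemic synthesis with classical resolution. It sets out from 3, 5 and 6.
- The same one-flask sequence is run with ligand-free Cu(OTf)2, which is less crowded and more Lewis acidic. It gives 8 as the racemate, that is together with its mirror image, the (1S,2S)-allyl keto thioester F1.
- Fukuyama reduction as in step 4 gives 9 together with the (1S,2R)-keto aldehyde F2.
- Condensation with (1R,2R)-N,N'-dimethyl-1,2-diphenylethane-1,2-diamine (Et2O, 4 Å molecular sieves, rt) turns the aldehyde group into two diastereomers, the imidazolidine of 9 F3 and the imidazolidine of the mirror-image aldehyde F4. These are separated by chromatography or crystallisation.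
- Dilute aq HCl–Et2O hydrolyses F3, and the route is rejoined at 9.

Step 15. Several processes may compete with carbonyl addition at the doubly flanked C9: γ-deprotonation of the hindered enone, attack at the ester, and retro-aldol cleavage of the β-alkoxy ester.
- The fallback replaces carbonyl addition by cross-coupling. It sets out from 14 and 22.
- KN(SiMe3)2 and PhNTf2 convert 14 into the C8=C9 enol triflate F5.
- Compound 22 is lithiated as in step 15 (23) and trapped with 9-methoxy-9-borabicyclo[3.3.1]nonane to give the lithium B-alkyl-B-methoxyborinate F6.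
- F6 is coupled with F5 (PdCl2(dppf), K3PO4, DMF–THF, 50 °C, B-alkyl Suzuki–Miyaura coupling) to give the tetrasubstituted 8(9)-olefin F7.
- Allylic oxidation of the ring methylene C7 (CrO3·3,5-dimethylpyrazole, CH2Cl2, −20 °C) gives 26, where the route is rejoined. Steps 10, 15 and 16 are bypassed.

Step 18. Mitsunobu displacement at the hindered allylic C7 may be slow. It may then give way to ionisation with loss of configuration or to elimination towards a diene, and either would erode the configuration at C9.
- The fallback sets out from 27. Formylation (HCO2H–Ac2O, pyridine, 0 °C) gives the 7β-formate F8.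
- Pd(OAc)2/n-Bu3P in THF (rt → reflux) ionises the formate from the α face.
- Loss of CO2 leaves a palladium hydride that hands hydrogen to the more substituted allyl terminus C9 on that same α face (palladium-catalysed hydrogenolysis of allylic formates). This gives 30, where the route is rejoined.

**Further compounds**

F1 | step 3 | methyl (1S,2S)-1-allyl-2-[1-(ethylsulfanyl)-2-methyl-1-oxopropan-2-yl]-6-oxocyclohexane-1-carboxylate (mirror image of 8) | O=C1CCC[C@H](C(C)(C)C(=O)SCC)[C@]1(CC=C)C(=O)OC
F2 | step 3 | methyl (1S,2R)-1-allyl-2-(2-methyl-1-oxopropan-2-yl)-6-oxocyclohexane-1-carboxylate (mirror image of 9) | O=C1CCC[C@H](C(C)(C)C=O)[C@]1(CC=C)C(=O)OC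
F3 | step 3 | (4R,5R)-1,3-dimethyl-4,5-diphenylimidazolidin-2-yl derivative (aminal) of 9 | O=C1CCC[C@@H](C(C)(C)C2N(C)[C@H](c3ccccc3)[C@@H](c3ccccc3)N2C)[C@@]1(CC=C)C(=O)OC
F4 | step 3 | (4R,5R)-1,3-dimethyl-4,5-diphenylimidazolidin-2-yl derivative (aminal) of F2 | O=C1CCC[C@H](C(C)(C)C2N(C)[C@H](c3ccccc3)[C@@H](c3ccccc3)N2C)[C@]1(CC=C)C(=O)OC
F5 | step 15 | C8=C9 enol triflate of 14 | FC(F)(F)S(=O)(=O)OC1=C(C)CC[C@H]2C(C)(C)[C@@H]3OC(C)(C)O[C@@H]3C[C@]12C(=O)OC
F6 | step 15 | lithium B-[(3R)-3-(tert-butyldimethylsilyloxy)-3-methylpent-4-en-1-yl]-B-methoxy-9-borabicyclo[3.3.1]nonanate | [Li+].C=C[C@](C)(O[Si](C)(C)C(C)(C)C)CC[B-]1(OC)C2CCCC1CCC2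
F7 | step 15 | methyl (13R)-13-(tert-butyldimethylsilyloxy)-2α,3α-isopropylidenedioxylabda-8,14-dien-20-oate | C=C[C@](C)(O[Si](C)(C)C(C)(C)C)CCC1=C(C)CC[C@H]2C(C)(C)[C@@H]3OC(C)(C)O[C@@H]3C[C@]12C(=O)OC
F8 | step 18 | 7β-formate of 27 | C=C[C@](C)(O[Si](C)(C)C(C)(C)C)CCC1=C(C)[C@@H](OC=O)C[C@H]2C(C)(C)[C@@H]3OC(C)(C)O[C@@H]3C[C@]12C(=O)OC
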